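**Retrosynthetic overview**

1. The acid comes from oxidation of a silyl-protected primary alcohol and the aryl ether from Mitsunobu coupling of a neopentyl alcohol with umbelliferone (coumarin bicycle bought intact). The remaining problem is the cyclohexane, numbered as in the target name: C1 (CH with the propanoic chain), C2 (quaternary, Me and CH2O), C3 (CHMe), C4 and C5 (CH2), C6 (C=CMe2).
2. Enabling feature: C3 and C6 are 1,4-related and each is flanked by two ring carbons, so the ring splits into two three-carbon units of opposite polarity. C5–C6–C1 is a 2-nitroallyl 1,3-dielectrophile (C6 = nitro carbon, C1 already carries the chain). C2–C3–C4 plus the exocyclic OCH2 carbon is methyl 2-methylacetoacetate, a 1,3-dinucleophile (C3 = ketone carbon, OCH2 = ester carbon, C2 methyl in place).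
3. Key disconnection: C1–C2 and C4–C5, made together in a catalytic asymmetric SN2′ alkylation/enamine Michael [3+3] annulation. It builds the only new ring, the quaternary C2 and the C1 stereocentre, and gives a 4-nitrocyclohexanone.
4. The nitro group at C6 becomes the isopropylidene (radical-anion coupling with 2-bromo-2-nitropropane, then loss of both nitro groups). The ketone at C3 becomes a methylidene, and hydroxyl-directed hydrogenation from the C2 CH2OH sets C3.
5. Ring order: cyclohexane (step 3) only; the chromenone enters as umbelliferone in step 9.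

Key step: step 3

Assumption: aldehyde 1 is treated as a catalogue compound, and the quinidine-derived squaramide is assumed to give the (2R,3S) series of 7 (its quinine-derived pseudo-enantiomer is used if the sense is opposite).

**Route**

Step 1
Reactants: 1 4-[(tert-butyldimethylsilyl)oxy]butanal; 2 2-nitroethanol
Product: 3 6-[(tert-butyldimethylsilyl)oxy]-2-nitrohexane-1,3-diol (mixture of diastereomers)
Conditions: 2 (1.5 equiv), Et3N (10 mol %), THF, 0 °C → rt
Reagents that add atoms: none
Why: Amine-catalysed Henry (nitroaldol) addition of the nitronate of 2 to an unhindered aliphatic aldehyde is reliable, the silyl ether is inert, and the two new stereocentres need no control because both become sp2 in step 2.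

Step 2
Reactants: 3 6-[(tert-butyldimethylsilyl)oxy]-2-nitrohexane-1,3-diol
Product: 5 (2E)-6-[(tert-butyldimethylsilyl)oxy]-2-nitrohex-2-en-1-yl acetate, via diacetate 4 (not isolated)
Conditions: Ac2O (2.5 equiv), pyridine, 4-(dimethylamino)pyridine (5 mol %), CH2Cl2, 0 °C; then Et3N (1.2 equiv), 0 °C → rt
Reagents that add atoms: acetic anhydride, CC(=O)OC(C)=O
Why: Acetylation of both hydroxyls followed by amine-induced E1cB loss of acetic acid from the β-acetoxy nitroalkane is the standard nitroalkene synthesis, and loss of the secondary acetate gives the conjugated trisubstituted (E)-nitroalkene, the thermodynamic isomer to which the terminal regioisomer should also funnel by reversible acetate SN2′ exchange.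

Step 3
Reactants: 5 (2E)-6-[(tert-butyldimethylsilyl)oxy]-2-nitrohex-2-en-1-yl acetate; 6 methyl 2-methyl-3-oxobutanoate
Product: 8 methyl (1R,2S,3S)-2-{3-[(tert-butyldimethylsilyl)oxy]propyl}-1-methyl-3-nitro-6-oxocyclohexane-1-carboxylate, via SN2′ adduct 7 (not isolated)
Conditions: 6 (1.1 equiv), 3-{[3,5-bis(trifluoromethyl)phenyl]amino}-4-{[(9R)-6′-methoxycinchonan-9-yl]amino}cyclobut-3-ene-1,2-dione (10 mol %), Na2CO3 (1.1 equiv), toluene, −20 °C; then pyrrolidine (20 mol %), PhCO2H (20 mol %), rt
Reagents that add atoms: none
Why: The squaramide NH groups bind the nitro group of 5 while the quinuclidine nitrogen deprotonates 6, whose α-carbon adds to C3 of the nitroalkene and the nitronate expels acetate (SN2′) to give 7 with the future C1–C2 ring bond (target numbering); pyrrolidine then converts the acetyl group of 7 into its terminal enamine, which adds to the CH2 end of the new nitroethene (future C4–C5 bond) before hydrolysis releases 8. The closest known reactions are the organocatalytic asymmetric SN2′ alkylation of nitroallylic acetates by 1,3-dicarbonyl compounds and the [3+3] α,α′-annulation of ketone enamines with 2-nitroallyl esters. The cyclohexanone closes in the 6-endo-trig mode, both carbons of the nitroethene ending up in the ring (enol-endo on the enamine side). The quaternary centre and the adjacent CH centre are both set in the SN2′ step by the catalyst, which fixes the face of the nitroalkene and, through the ion-paired enolate, the face of the nucleophile (required: 2R,3S in 7), whereas the nitro-bearing carbon of 8 is set by thermodynamic protonation (nitro equatorial, trans to the side chain) and is erased in step 5. The step needs attack by the α-carbon before the acetyl methyl (only the α-CH is acidic enough for the tertiary amine, and only the methyl can form an enamine once the α-carbon is quaternary), SN2′ rather than direct substitution (conjugate addition to the nitroalkene is the only low-energy path to acetate loss) and C- rather than O-cyclisation (secured by the enamine).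

Step 4
Reactants: 8 methyl (1R,2S,3S)-2-{3-[(tert-butyldimethylsilyl)oxy]propyl}-1-methyl-3-nitro-6-oxocyclohexane-1-carboxylate; 9 2-bromo-2-nitropropane
Product: 11 methyl (1R,2S)-2-{3-[(tert-butyldimethylsilyl)oxy]propyl}-1-methyl-3-nitro-3-(2-nitropropan-2-yl)-6-oxocyclohexane-1-carboxylate (either configuration at C3), via lithium nitronate 10 (not isolated)
Conditions: LiOMe (1.0 equiv), MeOH, 0 °C, evaporate; then 9 (1.5 equiv), DMSO, visible light, N2, rt
Reagents that add atoms: none
Why: The secondary nitro group is far more acidic than the ketone α-CH2, and its nitronate should be C-alkylated by the α-bromo nitroalkane through the light-promoted radical-anion chain (SRN1) mechanism, which is known to join two fully substituted carbons; the new quaternary stereocentre needs no control because it becomes sp2 in step 5.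

Step 5
Reactants: 11 methyl (1R,2S)-2-{3-[(tert-butyldimethylsilyl)oxy]propyl}-1-methyl-3-nitro-3-(2-nitropropan-2-yl)-6-oxocyclohexane-1-carboxylate
Product: 12 methyl (1R,2R)-2-{3-[(tert-butyldimethylsilyl)oxy]propyl}-1-methyl-6-oxo-3-(propan-2-ylidene)cyclohexane-1-carboxylate
Conditions: Na2S·9H2O (3 equiv), DMF, rt
Reagents that add atoms: none
Why: Single-electron reduction of the vicinal dinitro compound by sulfide expels two nitrite ions (reductive 1,2-elimination of vic-dinitroalkanes), a regiodefined route to tetrasubstituted alkenes that can place the double bond only between the ring carbon and the Me2C carbon and should leave ketone, ester and silyl ether untouched at room temperature.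

Step 6
Reactants: 12 methyl (1R,2R)-2-{3-[(tert-butyldimethylsilyl)oxy]propyl}-1-methyl-6-oxo-3-(propan-2-ylidene)cyclohexane-1-carboxylate
Product: 13 methyl (1R,2R)-2-{3-[(tert-butyldimethylsilyl)oxy]propyl}-1-methyl-6-methylidene-3-(propan-2-ylidene)cyclohexane-1-carboxylate
Conditions: Ph3PCH3Br, KOtBu, toluene, 0 → 80 °C
Reagents that add atoms: methyltriphenylphosphonium bromide, C[P+](c1ccccc1)(c1ccccc1)c1ccccc1.[Br-]
Why: Wittig methylenation with the small ylide Ph3P=CH2 converts α-quaternary cyclohexanones into methylidene compounds, the ester is unreactive, and no stereocentre can epimerise because the α-carbon is quaternary.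

Step 7
Reactants: 13 methyl (1R,2R)-2-{3-[(tert-butyldimethylsilyl)oxy]propyl}-1-methyl-6-methylidene-3-(propan-2-ylidene)cyclohexane-1-carboxylate
Product: 14 [(1R,2R)-2-{3-[(tert-butyldimethylsilyl)oxy]propyl}-1-methyl-6-methylidene-3-(propan-2-ylidene)cyclohexyl]methanol
Conditions: LiAlH4, Et2O, 0 °C → rt; then H2O
Reagents that add atoms: none
Why: Hydride reduction of the hindered methyl ester with LiAlH4 should give the neopentyl primary alcohol, both alkenes and the silyl ether being inert to hydride.

Step 8
Reactants: 14 [(1R,2R)-2-{3-[(tert-butyldimethylsilyl)oxy]propyl}-1-methyl-6-methylidene-3-(propan-2-ylidene)cyclohexyl]methanol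
Product: 15 [(1S,2R,6R)-2-{3-[(tert-butyldimethylsilyl)oxy]propyl}-1,6-dimethyl-3-(propan-2-ylidene)cyclohexyl]methanol
Conditions: [Ir(cod)(PCy3)(py)]PF6 (5 mol %), H2 (1 atm), CH2Cl2, 0 °C
Reagents that add atoms: none
Why: In this hydroxyl-directed homogeneous hydrogenation the cationic iridium complex binds the CH2OH group and delivers H2 to the same face of the neighbouring 1,1-disubstituted alkene, so the new ring hydrogen is cis to CH2OH and the new methyl cis to the quaternary methyl, while the remote tetrasubstituted isopropylidene should react far more slowly under these mild conditions.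

Step 9
Reactants: 15 [(1S,2R,6R)-2-{3-[(tert-butyldimethylsilyl)oxy]propyl}-1,6-dimethyl-3-(propan-2-ylidene)cyclohexyl]methanol; 16 7-hydroxy-2H-chromen-2-one (umbelliferone)
Product: 17 7-{[(1S,2R,6R)-2-{3-[(tert-butyldimethylsilyl)oxy]propyl}-1,6-dimethyl-3-(propan-2-ylidene)cyclohexyl]methoxy}-2H-chromen-2-one
Conditions: 16 (1.5 equiv), PPh3, diisopropyl azodicarboxylate, THF (concentrated), sonication, rt → 40 °C
Reagents that add atoms: none
Why: In this Mitsunobu etherification the acidic phenol (pKa about 8) protonates the betaine and its phenoxide displaces the alkoxyphosphonium at the primary carbon without touching a stereocentre, high concentration with sonication being the known remedy for the slow SN2 step at neopentyl carbinols.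

Step 10
Reactants: 17 7-{[(1S,2R,6R)-2-{3-[(tert-butyldimethylsilyl)oxy]propyl}-1,6-dimethyl-3-(propan-2-ylidene)cyclohexyl]methoxy}-2H-chromen-2-one
Product: 18 7-{[(1S,2R,6R)-2-(3-hydroxypropyl)-1,6-dimethyl-3-(propan-2-ylidene)cyclohexyl]methoxy}-2H-chromen-2-one
Conditions: HF·pyridine, pyridine, THF, 0 °C → rt
Reagents that add atoms: none
Why: Buffered fluoride cleavage of the primary silyl ether should leave the lactone, the aryl ether and the acid-sensitive tetrasubstituted alkene intact.

Step 11
Reactants: 18 7-{[(1S,2R,6R)-2-(3-hydroxypropyl)-1,6-dimethyl-3-(propan-2-ylidene)cyclohexyl]methoxy}-2H-chromen-2-one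
Product: 20 3-[(1R,2S,3R)-2,3-dimethyl-2-{[(2-oxo-2H-chromen-7-yl)oxy]methyl}-6-(propan-2-ylidene)cyclohexyl]propanoic acid, via aldehyde 19 (not isolated)
Conditions: (2,2,6,6-tetramethylpiperidin-1-yl)oxyl (20 mol %), PhI(OAc)2 (2.5 equiv), MeCN/H2O 1:1, rt
Reagents that add atoms: water, O
Why: Oxoammonium catalysis with PhI(OAc)2 as terminal oxidant takes the primary alcohol to the aldehyde and, through its hydrate in aqueous acetonitrile, to the acid, without attacking the tetrasubstituted alkene or the coumarin and with no epimerisable centre next to the new carbonyl.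

**Compound list**

1 | 4-[(tert-butyldimethylsilyl)oxy]butanal | O=CCCCO[Si](C)(C)C(C)(C)C | starting material
2 | 2-nitroethanol | OCC[N+](=O)[O-] | starting material
3 | 6-[(tert-butyldimethylsilyl)oxy]-2-nitrohexane-1,3-diol (diastereomer mixture, both centres lost in step 2) | OCC([N+](=O)[O-])C(O)CCCO[Si](C)(C)C(C)(C)C | intermediate
4 | 6-[(tert-butyldimethylsilyl)oxy]-2-nitrohexane-1,3-diyl diacetate (diastereomer mixture) | CC(=O)OCC([N+](=O)[O-])C(OC(C)=O)CCCO[Si](C)(C)C(C)(C)C | intermediate
5 | (2E)-6-[(tert-butyldimethylsilyl)oxy]-2-nitrohex-2-en-1-yl acetate | CC(=O)OC/C([N+](=O)[O-])=C\CCCO[Si](C)(C)C(C)(C)C | intermediate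
6 | methyl 2-methyl-3-oxobutanoate (racemic, configurationally labile) | CC(=O)C(C)C(=O)OC | starting material
7 | methyl (2R,3S)-2-acetyl-6-[(tert-butyldimethylsilyl)oxy]-2-methyl-3-(1-nitroethenyl)hexanoate | CC(=O)[C@](C)(C(=O)OC)[C@@H](C(=C)[N+](=O)[O-])CCCO[Si](C)(C)C(C)(C)C | intermediate
8 | methyl (1R,2S,3S)-2-{3-[(tert-butyldimethylsilyl)oxy]propyl}-1-methyl-3-nitro-6-oxocyclohexane-1-carboxylate | [O-][N+](=O)[C@H]1CCC(=O)[C@](C)(C(=O)OC)[C@@H]1CCCO[Si](C)(C)C(C)(C)C | intermediate
9 | 2-bromo-2-nitropropane | CC(C)(Br)[N+](=O)[O-] | starting material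
10 | lithium nitronate of 8 (aci-nitro salt at the former CH–NO2 carbon, other centres as in 8) | [Li+].[O-][N+]([O-])=C1CCC(=O)[C@](C)(C(=O)OC)[C@@H]1CCCO[Si](C)(C)C(C)(C)C | intermediate
11 | methyl (1R,2S)-2-{3-[(tert-butyldimethylsilyl)oxy]propyl}-1-methyl-3-nitro-3-(2-nitropropan-2-yl)-6-oxocyclohexane-1-carboxylate (C3 not controlled, lost in step 5) | CC(C)([N+](=O)[O-])C1([N+](=O)[O-])CCC(=O)[C@](C)(C(=O)OC)[C@@H]1CCCO[Si](C)(C)C(C)(C)C | intermediate
12 | methyl (1R,2R)-2-{3-[(tert-butyldimethylsilyl)oxy]propyl}-1-methyl-6-oxo-3-(propan-2-ylidene)cyclohexane-1-carboxylate | CC(C)=C1CCC(=O)[C@](C)(C(=O)OC)[C@@H]1CCCO[Si](C)(C)C(C)(C)C | intermediate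
13 | methyl (1R,2R)-2-{3-[(tert-butyldimethylsilyl)oxy]propyl}-1-methyl-6-methylidene-3-(propan-2-ylidene)cyclohexane-1-carboxylate | CC(C)=C1CCC(=C)[C@](C)(C(=O)OC)[C@@H]1CCCO[Si](C)(C)C(C)(C)C | intermediate
14 | [(1R,2R)-2-{3-[(tert-butyldimethylsilyl)oxy]propyl}-1-methyl-6-methylidene-3-(propan-2-ylidene)cyclohexyl]methanol | CC(C)=C1CCC(=C)[C@](C)(CO)[C@@H]1CCCO[Si](C)(C)C(C)(C)C | intermediate
15 | [(1S,2R,6R)-2-{3-[(tert-butyldimethylsilyl)oxy]propyl}-1,6-dimethyl-3-(propan-2-ylidene)cyclohexyl]methanol (ring methyls cis, side chain cis to CH2OH) | CC(C)=C1CC[C@@H](C)[C@](C)(CO)[C@@H]1CCCO[Si](C)(C)C(C)(C)C | intermediate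
16 | 7-hydroxy-2H-chromen-2-one (umbelliferone) | O=c1ccc2ccc(O)cc2o1 | starting material
17 | 7-{[(1S,2R,6R)-2-{3-[(tert-butyldimethylsilyl)oxy]propyl}-1,6-dimethyl-3-(propan-2-ylidene)cyclohexyl]methoxy}-2H-chromen-2-one | CC(C)=C1CC[C@@H](C)[C@](C)(COc2ccc3ccc(=O)oc3c2)[C@@H]1CCCO[Si](C)(C)C(C)(C)C | intermediate
18 | 7-{[(1S,2R,6R)-2-(3-hydroxypropyl)-1,6-dimethyl-3-(propan-2-ylidene)cyclohexyl]methoxy}-2H-chromen-2-one | CC(C)=C1CC[C@@H](C)[C@](C)(COc2ccc3ccc(=O)oc3c2)[C@@H]1CCCO | intermediate
19 | 3-[(1R,2S,3R)-2,3-dimethyl-2-{[(2-oxo-2H-chromen-7-yl)oxy]methyl}-6-(propan-2-ylidene)cyclohexyl]propanal | CC(C)=C1CC[C@@H](C)[C@](C)(COc2ccc3ccc(=O)oc3c2)[C@@H]1CCC=O | intermediate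
20 | 3-[(1R,2S,3R)-2,3-dimethyl-2-{[(2-oxo-2H-chromen-7-yl)oxy]methyl}-6-(propan-2-ylidene)cyclohexyl]propanoic acid | CC(C)=C1CC[C@@H](C)[C@](C)(COc2ccc3ccc(=O)oc3c2)[C@@H]1CCC(=O)O | target

Total step count: 11. Longest linear sequence: 11 steps (1 to 20).

**Steps most likely to fail**

Step 3. Facial discrimination at the prochiral enolate carbon may be poor, giving low diastereocontrol at the quaternary centre. A second molecule of 6 may also add to the nitroethene of 7, or the ring may close through oxygen.
Fallback, setting out from 5 and returning at 8: the same squaramide-catalysed SN2′ alkylation is run with dimethyl methylmalonate, which creates only the CH stereocentre, to give dimethyl 2-[(3S)-6-[(tert-butyldimethylsilyl)oxy]-2-nitrohex-1-en-3-yl]-2-methylpropanedioate F1. Michael addition of the lithium enolate of allyl acetate (LiN(SiMe3)2, THF, −78 °C) to its nitroethene gives prop-2-en-1-yl (5S)-5-{3-[(tert-butyldimethylsilyl)oxy]propyl}-6,6-bis(methoxycarbonyl)-4-nitroheptanoate F2. Dieckmann cyclisation (LiN(SiMe3)2, 2.2 equiv, THF, −78 → 0 °C) onto one of the two diastereotopic methyl esters gives 1-methyl 3-prop-2-en-1-yl (1R,6S)-6-{3-[(tert-butyldimethylsilyl)oxy]propyl}-1-methyl-5-nitro-2-oxocyclohexane-1,3-dicarboxylate F3. The quaternary centre is now set by diastereotopic-group selection (retained ester axial and cis to the side chain, epimers separable). Pd(PPh3)4 with morpholine removes the allyl ester, the β-keto acid loses CO2, and the route is rejoined at 8.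

Step 4. Bromine transfer between nitronate and reagent may scramble the coupling, the radical-anion coupling at the crowded ring carbon may be slow, or the nitronate may ring-open by retro-Michael loss of the β-keto ester enolate.
Fallback, setting out from 8 and returning at 12: a Nef reaction (NaOMe, then aqueous TiCl3 buffered with NH4OAc) gives methyl (1R,2S)-2-{3-[(tert-butyldimethylsilyl)oxy]propyl}-1-methyl-3,6-dioxocyclohexane-1-carboxylate F4. Its less hindered C3 ketone undergoes Wittig olefination with isopropylidenetriphenylphosphorane (isopropyltriphenylphosphonium iodide, n-BuLi, THF) to give 12. The ketone flanked by the quaternary carbon is too hindered for this bulky ylide.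

Step 9. Displacement at the neopentyl carbinol may be too slow, so that the alkoxyphosphonium intermediate decomposes before the phenoxide attacks.
Fallback, setting out from 15 and returning at 17: the polarity is reversed and the alkoxide of 15 is arylated by 7-bromo-2H-chromen-2-one under palladium catalysis (Pd(OAc)2, RockPhos, Cs2CO3, toluene, 90 °C). This makes no new compound (F0).

Further compounds
F1 | step 3 | dimethyl 2-[(3S)-6-[(tert-butyldimethylsilyl)oxy]-2-nitrohex-1-en-3-yl]-2-methylpropanedioate | COC(=O)C(C)(C(=O)OC)[C@@H](C(=C)[N+](=O)[O-])CCCO[Si](C)(C)C(C)(C)C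
F2 | step 3 | prop-2-en-1-yl (5S)-5-{3-[(tert-butyldimethylsilyl)oxy]propyl}-6,6-bis(methoxycarbonyl)-4-nitroheptanoate (C4 epimers) | COC(=O)C(C)(C(=O)OC)[C@@H](C(CCC(=O)OCC=C)[N+](=O)[O-])CCCO[Si](C)(C)C(C)(C)C
F3 | step 3 | 1-methyl 3-prop-2-en-1-yl (1R,6S)-6-{3-[(tert-butyldimethylsilyl)oxy]propyl}-1-methyl-5-nitro-2-oxocyclohexane-1,3-dicarboxylate (C3 and C5 epimers) | [O-][N+](=O)C1CC(C(=O)OCC=C)C(=O)[C@](C)(C(=O)OC)[C@@H]1CCCO[Si](C)(C)C(C)(C)C
F4 | step 4 | methyl (1R,2S)-2-{3-[(tert-butyldimethylsilyl)oxy]propyl}-1-methyl-3,6-dioxocyclohexane-1-carboxylate | O=C1CCC(=O)[C@](C)(C(=O)OC)[C@@H]1CCCO[Si](C)(C)C(C)(C)C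
F0 | step 9 | none | none
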